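**Plan**
- Retrosynthesis (labdane numbering): C12–C13 is cut to a decalin-ethyl Grignard reagent and methyl crotonate; ring B is opened at C9–C10 (with C5–H and the C7=C8 alkene) to a monocyclic diene; C5–C6 is cut to a ring-A enol triflate and a C6–C12 alkylzinc.
- Forward: ring A is ketoisophorone (C1–C5, C10 and three methyls in place, its C4 carbonyl becoming the C2 oxygen); the E-alkene chain is attached by Negishi coupling; ring B is closed by a superacid cation–olefin cyclisation; the side chain is completed last.
- Feature that makes the key step possible: C12 is an unbranched CH2 insulated from ring B by C11, and C13 is a methyl-bearing CH standing β to the oxygen-bearing C15. A primary alkyl nucleophile and the β-carbon of a crotonate therefore map exactly onto C12–C13(C16)–C14–C15.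
- Stereochemistry: C2 from Ru-catalysed asymmetric transfer hydrogenation; C5, C9 and C10 relayed from C2 in the chair-like cyclisation (equatorial C2–O, E-alkene); C13 from the chiral copper catalyst of the key step.

Key step: step 11

Assumption: labdane numbering is used for the decalin and its precursors, and the sense of induction of the two catalytic asymmetric steps (1 and 11) is taken from the usual models for these catalyst families, the antipodal ligand being used if a model run shows the opposite sense.

Step 1
Reactants: 1 ketoisophorone (2,6,6-trimethylcyclohex-2-ene-1,4-dione)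
Product: 2 (R)-4-hydroxy-2,6,6-trimethylcyclohex-2-en-1-one
Conditions: RuCl(p-cymene)[(R,R)-TsDPEN] (0.5 mol %), HCO2H/Et3N (5:2), CH2Cl2, 25 °C
Reagents that add atoms: none
Why: Ru/TsDPEN asymmetric transfer hydrogenation should reduce only the unhindered C4 carbonyl (flanked by CH= and CH2, while C1 is blocked by CMe2 and CMe=), and the alkenyl/alkyl differentiation by the chiral Ru–H/N–H pair sets the carbinol centre (the future C2) as R.

Step 2
Reactants: 2 (R)-4-hydroxy-2,6,6-trimethylcyclohex-2-en-1-one
Product: 3 (R)-3,5,5-trimethyl-4-oxocyclohex-2-en-1-yl N,N-diisopropylcarbamate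
Conditions: N,N-diisopropylcarbamoyl chloride, pyridine, DMAP (cat.), 70 °C
Reagents that add atoms: N,N-diisopropylcarbamoyl chloride, CC(C)N(C(C)C)C(=O)Cl
Why: Carbamoylation of the secondary alcohol installs a group that should survive hydride, zinc and Grignard reagents, fluorosulfuric acid (as its O-protonated, non-participating form) and methanolysis, and is removed by LiAlH4 in step 12.

Step 3
Reactants: 3 (R)-3,5,5-trimethyl-4-oxocyclohex-2-en-1-yl N,N-diisopropylcarbamate
Product: 5 (S)-3,5,5-trimethyl-4-(trifluoromethylsulfonyloxy)cyclohex-3-en-1-yl N,N-diisopropylcarbamate, via lithium enolate 4 (not isolated)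
Conditions: L-Selectride, THF, −78 °C; then PhNTf2, −78 °C to rt
Reagents that add atoms: N-phenyl-bis(trifluoromethanesulfonimide), O=S(=O)(N(c1ccccc1)S(=O)(=O)C(F)(F)F)C(F)(F)F
Why: Reductive triflation: conjugate hydride delivery to the β-unsubstituted, carbonyl-hindered enone gives a single regiodefined enolate, and its O-triflation fixes the tetrasubstituted C5=C10 alkene without touching the carbinol centre.

Step 4
Reactants: 6 tert-butyl(but-3-yn-1-yloxy)dimethylsilane
Product: 8 (E)-6-(tert-butyldimethylsilyloxy)-4-methylhex-3-en-1-ol, via alkenylalane 7 (not isolated)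
Conditions: Me3Al, Cp2ZrCl2 (25 mol %), CH2Cl2, 0 °C to rt; then n-BuLi, −78 °C; then oxirane, −78 to 0 °C; aq. work-up
Reagents that add atoms: trimethylaluminium, C[Al](C)C; oxirane, C1CO1
Why: Zirconium-catalysed methylalumination adds Me and Al syn with Al at the terminal carbon, and the derived alanate opens oxirane with retention, so the E-trisubstituted alkene (the future C8=C9) is set by the syn addition.

Step 5
Reactants: 8 (E)-6-(tert-butyldimethylsilyloxy)-4-methylhex-3-en-1-ol
Product: 9 (E)-6-(tert-butyldimethylsilyloxy)-4-methylhex-3-en-1-yl acetate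
Conditions: Ac2O, pyridine, DMAP (cat.), CH2Cl2, 0 °C to rt
Reagents that add atoms: acetic anhydride, CC(=O)OC(C)=O
Why: Routine acetylation; the acetate is inert in steps 6–8 and keeps the C12 oxygen from capturing the C8 cation as a cyclic ether in step 8.

Step 6
Reactants: 9 (E)-6-(tert-butyldimethylsilyloxy)-4-methylhex-3-en-1-yl acetate
Product: 10 (E)-6-bromo-4-methylhex-3-en-1-yl acetate
Conditions: Ph3PBr2, CH2Cl2, 0 °C to rt
Reagents that add atoms: dibromotriphenylphosphorane, BrP(Br)(c1ccccc1)(c1ccccc1)c1ccccc1
Why: Direct conversion of a primary silyl ether into the bromide through the alkoxyphosphonium bromide (SN2 by bromide), which spares the acetate and the alkene.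

Step 7
Reactants: 10 (E)-6-bromo-4-methylhex-3-en-1-yl acetate; 5 (S)-3,5,5-trimethyl-4-(trifluoromethylsulfonyloxy)cyclohex-3-en-1-yl N,N-diisopropylcarbamate
Product: 12 (S)-4-[(E)-6-acetoxy-3-methylhex-3-en-1-yl]-3,5,5-trimethylcyclohex-3-en-1-yl N,N-diisopropylcarbamate, via alkylzinc bromide 11 (not isolated)
Conditions: Zn dust (activated), LiCl, THF, 50 °C; then 5, Pd(OAc)2 (3 mol %), SPhos (6 mol %), THF/NMP, 25 to 50 °C
Reagents that add atoms: none
Why: Negishi sp3–sp2 coupling: zinc inserts into the primary C–Br bond without touching the acetate, and the bulky biarylphosphine palladium catalyst should join the primary alkylzinc to the hindered enol triflate faster than β-hydride elimination, forming C5–C6.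

Step 8
Reactants: 12 (S)-4-[(E)-6-acetoxy-3-methylhex-3-en-1-yl]-3,5,5-trimethylcyclohex-3-en-1-yl N,N-diisopropylcarbamate
Product: 13 (2R,5R,9R,10R)-2-(diisopropylcarbamoyloxy)-13,14,15,16-tetranorlabd-7-en-12-yl acetate
Conditions: FSO3H (5 equiv), 2-nitropropane, −78 °C, 30 min; Et3N quench at −78 °C; aq. NaHCO3
Reagents that add atoms: none
Why: Superacid cation–olefin cyclisation of the type known for monocyclic homofarnesyl and farnesyl acetates: protonation at C5 gives the tertiary C10 cation, C9 of the E-alkene attacks it 6-endo through a chair transition state in which the O-protonated carbamate at C2 is equatorial (so C2 selects the ring face and fixes C5-H/C10-Me trans and the C9 chain equatorial), and the C8 cation loses H-7 to give the trisubstituted C7=C8 alkene.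

Step 9
Reactants: 13 (2R,5R,9R,10R)-2-(diisopropylcarbamoyloxy)-13,14,15,16-tetranorlabd-7-en-12-yl acetate
Product: 14 (2R,5R,9R,10R)-12-hydroxy-13,14,15,16-tetranorlabd-7-en-2-yl N,N-diisopropylcarbamate
Conditions: K2CO3 (cat.), MeOH, 0 °C to rt
Reagents that add atoms: none
Why: Base-catalysed methanolysis cleaves the primary acetate, while the hindered N,N-dialkyl carbamate is inert to carbonate in methanol.

Step 10
Reactants: 14 (2R,5R,9R,10R)-12-hydroxy-13,14,15,16-tetranorlabd-7-en-2-yl N,N-diisopropylcarbamate
Product: 15 (2R,5R,9R,10R)-12-bromo-13,14,15,16-tetranorlabd-7-en-2-yl N,N-diisopropylcarbamate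
Conditions: CBr4, PPh3, CH2Cl2, 0 °C
Reagents that add atoms: tetrabromomethane, BrC(Br)(Br)Br
Why: Appel bromination (SN2 at the primary carbinol) under neutral conditions that leave the C7=C8 alkene and the carbamate untouched.

Step 11
Reactants: 15 (2R,5R,9R,10R)-12-bromo-13,14,15,16-tetranorlabd-7-en-2-yl N,N-diisopropylcarbamate; 16 methyl (E)-but-2-enoate (methyl crotonate)
Product: 18 methyl (2R,5R,9R,10R,13S)-2-(diisopropylcarbamoyloxy)labd-7-en-15-oate, via Grignard reagent 17 (not isolated)
Conditions: Mg, I2 (cat.), Et2O, 35 °C; then added over 2 h to 16 (1.5 equiv), CuBr·SMe2 (5 mol %), (R,S)-Josiphos (6 mol %), t-BuOMe, −75 °C; MeOH, then aq. NH4Cl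
Reagents that add atoms: none
Why: The Grignard reagent transmetalates to the Josiphos-bound copper(I) centre, the alkylcopper forms a π-complex with the s-cis crotonate, oxidative addition at the β-carbon (C13) gives a σ-copper(III) species, and reductive elimination forms C12–C13 and a magnesium enolate that is protonated on quench. The closest known reaction type is the copper/ferrocenyl-diphosphine-catalysed enantioselective conjugate addition of primary alkyl Grignard reagents to crotonates and enethioates. No ring is closed. The new stereocentre C13 is controlled by the ligand alone, which selects the enantioface of the planar crotonate; the nearest decalin stereocentre (C9) is three bonds from the reacting carbon, so no matched/mismatched effect is expected. The step needs 1,4- over 1,2-selectivity and high face selectivity, which the low temperature, slow addition of the limiting Grignard reagent, the weakly coordinating ether solvent and the phosphine-bound cuprate should secure, while the carbamate and the trisubstituted alkene are inert to RMgBr. The adduct carries all carbons of the target with C15 one reduction away from the required oxidation level.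

Step 12
Reactants: 18 methyl (2R,5R,9R,10R,13S)-2-(diisopropylcarbamoyloxy)labd-7-en-15-oate
Product: 19 (2R,5R,9R,10R,13S)-labd-7-ene-2,15-diol
Conditions: LiAlH4 (excess), THF, 0 °C to reflux; aq. NaOH work-up
Reagents that add atoms: none
Why: LiAlH4 reduces the methyl ester to the C15 primary alcohol and cleaves the carbamate by attack at its acyl carbon, so the C2–O bond and its configuration are untouched.

Step 13
Reactants: 19 (2R,5R,9R,10R,13S)-labd-7-ene-2,15-diol
Product: 20 (2R,5R,9R,10R,13S)-labd-7-ene-2,15-diyl diacetate (CNP0220683.1)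
Conditions: Ac2O, pyridine, DMAP (cat.), CH2Cl2, rt
Reagents that add atoms: acetic anhydride, CC(=O)OC(C)=O
Why: DMAP-catalysed acetylation of the primary and the equatorial secondary hydroxyl gives the diacetate without affecting any stereocentre.

**Compound list**
1 | ketoisophorone (2,6,6-trimethylcyclohex-2-ene-1,4-dione) | CC1=CC(=O)CC(C)(C)C1=O | starting material
2 | (R)-4-hydroxy-2,6,6-trimethylcyclohex-2-en-1-one | CC1=C[C@H](O)CC(C)(C)C1=O | intermediate
3 | (R)-3,5,5-trimethyl-4-oxocyclohex-2-en-1-yl N,N-diisopropylcarbamate | CC1=C[C@H](OC(=O)N(C(C)C)C(C)C)CC(C)(C)C1=O | intermediate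
4 | lithium (S)-4-(diisopropylcarbamoyloxy)-2,6,6-trimethylcyclohex-1-en-1-olate | CC1=C(O[Li])C(C)(C)C[C@@H](OC(=O)N(C(C)C)C(C)C)C1 | intermediate (not isolated)
5 | (S)-3,5,5-trimethyl-4-(trifluoromethylsulfonyloxy)cyclohex-3-en-1-yl N,N-diisopropylcarbamate | CC1=C(OS(=O)(=O)C(F)(F)F)C(C)(C)C[C@@H](OC(=O)N(C(C)C)C(C)C)C1 | intermediate
6 | tert-butyl(but-3-yn-1-yloxy)dimethylsilane | C#CCCO[Si](C)(C)C(C)(C)C | starting material
7 | (E)-[4-(tert-butyldimethylsilyloxy)-2-methylbut-1-en-1-yl]dimethylalane | C[Al](C)/C=C(\C)CCO[Si](C)(C)C(C)(C)C | intermediate (not isolated)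
8 | (E)-6-(tert-butyldimethylsilyloxy)-4-methylhex-3-en-1-ol | OCC/C=C(\C)CCO[Si](C)(C)C(C)(C)C | intermediate
9 | (E)-6-(tert-butyldimethylsilyloxy)-4-methylhex-3-en-1-yl acetate | CC(=O)OCC/C=C(\C)CCO[Si](C)(C)C(C)(C)C | intermediate
10 | (E)-6-bromo-4-methylhex-3-en-1-yl acetate | CC(=O)OCC/C=C(\C)CCBr | intermediate
11 | (E)-(6-acetoxy-3-methylhex-3-en-1-yl)zinc bromide | CC(=O)OCC/C=C(\C)CC[Zn]Br | intermediate (not isolated)
12 | (S)-4-[(E)-6-acetoxy-3-methylhex-3-en-1-yl]-3,5,5-trimethylcyclohex-3-en-1-yl N,N-diisopropylcarbamate | CC(=O)OCC/C=C(\C)CCC1=C(C)C[C@H](OC(=O)N(C(C)C)C(C)C)CC1(C)C | intermediate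
13 | (2R,5R,9R,10R)-2-(diisopropylcarbamoyloxy)-13,14,15,16-tetranorlabd-7-en-12-yl acetate | CC(=O)OCC[C@@H]1C(C)=CC[C@@H]2C(C)(C)C[C@@H](OC(=O)N(C(C)C)C(C)C)C[C@@]12C | intermediate
14 | (2R,5R,9R,10R)-12-hydroxy-13,14,15,16-tetranorlabd-7-en-2-yl N,N-diisopropylcarbamate | OCC[C@@H]1C(C)=CC[C@@H]2C(C)(C)C[C@@H](OC(=O)N(C(C)C)C(C)C)C[C@@]12C | intermediate
15 | (2R,5R,9R,10R)-12-bromo-13,14,15,16-tetranorlabd-7-en-2-yl N,N-diisopropylcarbamate | BrCC[C@@H]1C(C)=CC[C@@H]2C(C)(C)C[C@@H](OC(=O)N(C(C)C)C(C)C)C[C@@]12C | intermediate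
16 | methyl (E)-but-2-enoate | C/C=C/C(=O)OC | starting material
17 | [(2R,5R,9R,10R)-2-(diisopropylcarbamoyloxy)-13,14,15,16-tetranorlabd-7-en-12-yl]magnesium bromide | Br[Mg]CC[C@@H]1C(C)=CC[C@@H]2C(C)(C)C[C@@H](OC(=O)N(C(C)C)C(C)C)C[C@@]12C | intermediate (not isolated)
18 | methyl (2R,5R,9R,10R,13S)-2-(diisopropylcarbamoyloxy)labd-7-en-15-oate | COC(=O)C[C@@H](C)CC[C@@H]1C(C)=CC[C@@H]2C(C)(C)C[C@@H](OC(=O)N(C(C)C)C(C)C)C[C@@]12C | intermediate
19 | (2R,5R,9R,10R,13S)-labd-7-ene-2,15-diol | OCC[C@@H](C)CC[C@@H]1C(C)=CC[C@@H]2C(C)(C)C[C@@H](O)C[C@@]12C | intermediate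
20 | (2R,5R,9R,10R,13S)-labd-7-ene-2,15-diyl diacetate | CC(=O)OCC[C@@H](C)CC[C@@H]1C(C)=CC[C@@H]2C(C)(C)C[C@@H](OC(C)=O)C[C@@]12C | target

**Step count**
Total steps: 13. Longest linear sequence: 10 steps (1 to 20 through steps 1–3 and 7–13; the chain branch from 6 through steps 4–13 is equally long).

**Steps most likely to fail**

Step 8. What may go wrong: unselective proton loss from the C8 cation (exocyclic C8=C17 or tetrasubstituted C8=C9 alkene), incomplete transfer of the C2 configuration to the ring fusion, or hydride and methyl shifts of the long-lived cation. Fallback, from 12 back to 13: the alkene position is set in a separate radical step instead of by the cationic termination. The cyclisation is quenched early at −78 °C, and the olefin mixture is carried on; its expected main contaminant is the exocyclic isomer (2R,5R,9R,10R)-2-(diisopropylcarbamoyloxy)-13,14,15,16-tetranorlabd-8(17)-en-12-yl acetate F1. The mixture is treated with Co(salen)Cl (cat.) and PhSiH3 (cat.) in benzene at room temperature. Hydrogen-atom transfer to the exocyclic methylene and return of hydrogen from the less hindered C7–H should move the alkene one position into the ring and converge F1 on 13. Any diastereomer or C8=C9 isomer, which this step cannot recycle, is removed on silver nitrate-impregnated silica.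

Step 11. What may go wrong: competing 1,2-addition to the ester, homocoupling of the Grignard reagent, or insufficient enantioface differentiation. Fallback, from 17 back to 19: C13 is taken from the chiral pool and the bond is made by stereospecific substitution. (S)-Butane-1,3-diol is pivaloylated at the primary hydroxyl (PivCl, pyridine, −20 °C) to (S)-3-hydroxybutyl pivalate F2 and tosylated (TsCl, pyridine) to (S)-4-(pivaloyloxy)butan-2-yl 4-methylbenzenesulfonate F3. Copper-catalysed coupling of 17 with F3 (CuI, TMEDA, LiOMe, THF, 0 °C; SN2 with inversion at the secondary carbon) should give (2R,5R,9R,10R,13S)-2-(diisopropylcarbamoyloxy)labd-7-en-15-yl pivalate F4. LiAlH4 (THF, reflux) then removes pivalate and carbamate together to give 19.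

Step 7. What may go wrong: slow oxidative addition and transmetalation at the doubly flanked tetrasubstituted triflate, with protodezincation or β-hydride elimination of the alkyl partner taking over. Fallback, from 5 back to 12: the sp3–sp2 bond is moved away from the hindered carbon. Stille vinylation of 5 (tributyl(vinyl)stannane, Pd2(dba)3, AsPh3, NMP) gives the diene (S)-3,5,5-trimethyl-4-vinylcyclohex-3-en-1-yl N,N-diisopropylcarbamate F5. Pent-3-yn-1-ol is acetylated to pent-3-yn-1-yl acetate F6 and converted by hydrozirconation–iodination (Cp2Zr(H)Cl, then I2) into (E)-4-iodopent-3-en-1-yl acetate F7. 9-BBN adds to the vinyl group of F5 to give (S)-4-[2-(9-borabicyclo[3.3.1]nonan-9-yl)ethyl]-3,5,5-trimethylcyclohex-3-en-1-yl N,N-diisopropylcarbamate F8. B-alkyl Suzuki coupling of F8 with the unhindered vinyl iodide F7 (PdCl2(dppf), Cs2CO3, DMF/THF/H2O) forms C7–C8 and gives 12.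

**Further compounds**
F1 | step 8 | (2R,5R,9R,10R)-2-(diisopropylcarbamoyloxy)-13,14,15,16-tetranorlabd-8(17)-en-12-yl acetate | CC(=O)OCC[C@@H]1C(=C)CC[C@@H]2C(C)(C)C[C@@H](OC(=O)N(C(C)C)C(C)C)C[C@@]12C
F2 | step 11 | (S)-3-hydroxybutyl pivalate | C[C@H](O)CCOC(=O)C(C)(C)C
F3 | step 11 | (S)-4-(pivaloyloxy)butan-2-yl 4-methylbenzenesulfonate | C[C@H](OS(=O)(=O)c1ccc(C)cc1)CCOC(=O)C(C)(C)C
F4 | step 11 | (2R,5R,9R,10R,13S)-2-(diisopropylcarbamoyloxy)labd-7-en-15-yl pivalate | CC(C)(C)C(=O)OCC[C@@H](C)CC[C@@H]1C(C)=CC[C@@H]2C(C)(C)C[C@@H](OC(=O)N(C(C)C)C(C)C)C[C@@]12C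
F5 | step 7 | (S)-3,5,5-trimethyl-4-vinylcyclohex-3-en-1-yl N,N-diisopropylcarbamate | C=CC1=C(C)C[C@H](OC(=O)N(C(C)C)C(C)C)CC1(C)C
F6 | step 7 | pent-3-yn-1-yl acetate | CC#CCCOC(C)=O
F7 | step 7 | (E)-4-iodopent-3-en-1-yl acetate | CC(=O)OCC/C=C(\C)I
F8 | step 7 | (S)-4-[2-(9-borabicyclo[3.3.1]nonan-9-yl)ethyl]-3,5,5-trimethylcyclohex-3-en-1-yl N,N-diisopropylcarbamate | CC1=C(CCB2C3CCCC2CCC3)C(C)(C)C[C@@H](OC(=O)N(C(C)C)C(C)C)C1
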